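**Retrosynthetic overview** (locants: C1 lactone carbonyl, C7 lactone carbinol, C8–C10 cyclopropane with C9 as its CH2, C11=C12 E, C13/C14 diol, C16=C17 Z)
1. The C11=C12 alkene is cut by Julia–Kocienski olefination into a cyclopropylmethyl sulfone that already carries the finished oxocan-2-one and a C12–C22 α-alkoxy aldehyde.
2. The aldehyde comes from L-threitol acetonide (L-tartaric acid pool): its four carbons become C12–C15 and its two stereocenters become C13 and C14; the Z-alkene comes from triflate alkynylation with hept-1-yne and Lindlar reduction.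
3. The oxocan-2-one is closed at the C2–C3 bond by 8-endo-trig cyclisation of the (alkoxycarbonyl)methyl radical of a C7 bromoacetate onto the C3=C4 vinyl group, which gives the saturated lactone directly.
4. Enabling feature: the O1–C1 ester bond keeps its preferred Z (s-trans) geometry in an eight-membered transition state, and ring atoms C2–C6 are bare CH2 groups, so the electrophilic C2 radical attacks the free CH2 terminus C3 and the C4 radical needs only a hydrogen atom.
5. Ring order: cyclopropane first (hydroxyl-directed Simmons–Smith on an (R,E)-allylic alcohol whose C7 center comes from asymmetric transfer hydrogenation of an ynone), then the oxocan-2-one.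

Key step: step 6

Assumption: conjugate bases formed in situ (alkoxides, the acetylide, the sulfonyl carbanion) are treated as forms of their parent compounds; the two carbon radicals of step 6 are listed as unisolated intermediates.

**Step 1**
Reactants: 1 pent-4-enoyl chloride; 2 tert-butyldimethyl(prop-2-yn-1-yloxy)silane
Product: 3 1-[(tert-butyldimethylsilyl)oxy]non-8-en-2-yn-4-one
Conditions: PdCl2(PPh3)2 (2 mol%), CuI (4 mol%), Et3N, THF, rt
Reagents that add atoms: none
Why: Acyl Sonogashira coupling joins the acid chloride carbon (C7) to the terminal alkyne carbon (C8) at room temperature, where the silyl ether and the isolated vinyl group should not react; no stereocenter is formed.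

**Step 2**
Reactants: 3 1-[(tert-butyldimethylsilyl)oxy]non-8-en-2-yn-4-one
Product: 4 (4R)-1-[(tert-butyldimethylsilyl)oxy]non-8-en-2-yn-4-ol
Conditions: Ru[(R,R)-TsNCH(Ph)CH(Ph)NH](p-cymene) (1 mol%), i-PrOH, rt
Reagents that add atoms: none
Why: Noyori asymmetric transfer hydrogenation of an alkynyl alkyl ketone, in which the (R,R)-diamine complex should deliver hydride to the face giving the (R)-carbinol (the sense known for ynones, the alkynyl group taking the role of an aryl group), sets C7 while alkyne and alkene stay untouched under base-free conditions.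

**Step 3**
Reactants: 4 (4R)-1-[(tert-butyldimethylsilyl)oxy]non-8-en-2-yn-4-ol
Product: 5 (2E,4R)-1-[(tert-butyldimethylsilyl)oxy]nona-2,8-dien-4-ol
Conditions: NaAlH2(OCH2CH2OMe)2, THF, −20 → 0 °C; aq. Rochelle salt
Reagents that add atoms: none
Why: Red-Al reduction of a propargylic alcohol proceeds by alkoxide-directed trans-hydroalumination, so protonolysis should give only the E-allylic alcohol with C7 unchanged, the low temperature being chosen to suppress loss of the silyloxy group to an allene.

**Step 4**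
Reactants: 5 (2E,4R)-1-[(tert-butyldimethylsilyl)oxy]nona-2,8-dien-4-ol
Product: 6 (1R)-1-[(1R,2R)-2-{[(tert-butyldimethylsilyl)oxy]methyl}cyclopropyl]pent-4-en-1-ol
Conditions: Et2Zn (3 equiv), CH2I2 (3 equiv), CH2Cl2, −10 → 0 °C
Reagents that add atoms: diiodomethane (ICI)
Why: Hydroxyl-directed Simmons–Smith cyclopropanation (Furukawa variant): the zinc alkoxide at C7 delivers CH2 to the alkene face on its own side in the conformer of least allylic strain, which for E-allylic secondary alcohols should give the syn cyclopropylcarbinol, so C8 and C10 are set by C7, the trans ring follows from the E-alkene, and the undirected terminal alkene reacts far more slowly.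

**Step 5**
Reactants: 6 (1R)-1-[(1R,2R)-2-{[(tert-butyldimethylsilyl)oxy]methyl}cyclopropyl]pent-4-en-1-ol; 7 bromoacetyl bromide
Product: 8 (1R)-1-[(1R,2R)-2-{[(tert-butyldimethylsilyl)oxy]methyl}cyclopropyl]pent-4-en-1-yl bromoacetate
Conditions: pyridine, CH2Cl2, 0 °C
Reagents that add atoms: none
Why: Acylation of the secondary cyclopropylcarbinol with an acyl bromide and pyridine is fast at 0 °C and does not ionise the cyclopropylcarbinyl C–O bond, so C7 is retained.

**Step 6**
Reactants: 8 (1R)-1-[(1R,2R)-2-{[(tert-butyldimethylsilyl)oxy]methyl}cyclopropyl]pent-4-en-1-yl bromoacetate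
Product: 11 (8R)-8-[(1R,2R)-2-{[(tert-butyldimethylsilyl)oxy]methyl}cyclopropyl]oxocan-2-one, via ester-stabilised C2 radical 9 (not isolated), via cyclised C4 radical 10 (not isolated)
Conditions: Bu3SnH (1.3 equiv) and AIBN (0.2 equiv) added by syringe pump over 6 h, benzene, reflux, 0.003 M in 8
Reagents that add atoms: none
Why: The tributylstannyl radical abstracts bromine to give the electrophilic (alkoxycarbonyl)methyl radical 9, which adds through an 8-endo-trig transition state to the unsubstituted C3 terminus of the C3=C4 alkene, forming the C2–C3 bond, and the secondary C4 radical 10 is then reduced by Bu3SnH to the saturated lactone. The closest known reaction type is the 8-endo cyclisation of (alkoxycarbonyl)methyl radicals generated from bromoacetates of pent-4-en-1-ols, which gives heptanolactones. The only ring closed is the eight-membered lactone, by 8-endo-trig radical closure. No new stereocenter is created (C3 and C4 end as CH2), and C7, C8 and C10 are retained because neither radical is adjacent to the cyclopropane, so no cyclopropylcarbinyl radical can form. The step needs 8-endo over 7-exo regioselectivity and cyclisation over premature reduction: the Z ester geometry is kept in the 8-endo transition state, the electrophilic radical prefers the terminal CH2, the branched C7 substituent favours the folded rotamer, and slow stannane addition at high dilution keeps the hydrogen-donor concentration low.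

**Step 7**
Reactants: 11 (8R)-8-[(1R,2R)-2-{[(tert-butyldimethylsilyl)oxy]methyl}cyclopropyl]oxocan-2-one
Product: 12 (8R)-8-[(1R,2R)-2-(hydroxymethyl)cyclopropyl]oxocan-2-one
Conditions: HF·pyridine, pyridine, THF, 0 °C → rt
Reagents that add atoms: none
Why: Fluoride cleavage of the primary silyl ether under buffered HF·pyridine conditions should leave the medium-ring lactone and the cyclopropane intact.

**Step 8**
Reactants: 12 (8R)-8-[(1R,2R)-2-(hydroxymethyl)cyclopropyl]oxocan-2-one
Product: 13 (8R)-8-[(1R,2R)-2-{[(1-phenyl-1H-tetrazol-5-yl)sulfanyl]methyl}cyclopropyl]oxocan-2-one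
Conditions: 1-phenyl-1H-tetrazole-5-thiol, PPh3, DIAD, THF, 0 °C → rt
Reagents that add atoms: 1-phenyl-1H-tetrazole-5-thiol (Sc1nnnn1-c1ccccc1)
Why: Mitsunobu reaction with an acidic thiol: SN2 displacement at the primary C11 carbon should proceed without cyclopropylcarbinyl rearrangement and touches no stereocenter.

**Step 9**
Reactants: 13 (8R)-8-[(1R,2R)-2-{[(1-phenyl-1H-tetrazol-5-yl)sulfanyl]methyl}cyclopropyl]oxocan-2-one
Product: 14 (8R)-8-[(1R,2R)-2-{[(1-phenyl-1H-tetrazol-5-yl)sulfonyl]methyl}cyclopropyl]oxocan-2-one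
Conditions: mCPBA (2.5 equiv), NaHCO3, CH2Cl2, 0 °C → rt
Reagents that add atoms: 3-chloroperoxybenzoic acid (OOC(=O)c1cccc(Cl)c1)
Why: Peracid oxidation of the sulfide to the sulfone; the molecule contains no alkene at this stage and the buffered medium protects the lactone.

**Step 10**
Reactants: 15 [(4S,5S)-2,2-dimethyl-1,3-dioxolane-4,5-diyl]dimethanol (2,3-O-isopropylidene-L-threitol)
Product: 16 [(4S,5S)-5-{[(tert-butyldimethylsilyl)oxy]methyl}-2,2-dimethyl-1,3-dioxolan-4-yl]methanol
Conditions: NaH (1.0 equiv), THF, 0 °C → rt; then TBSCl (1.0 equiv)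
Reagents that add atoms: tert-butyldimethylsilyl chloride (CC(C)(C)[Si](C)(C)Cl)
Why: Monosilylation of a C2-symmetric 1,4-diol through its monosodium alkoxide, the two hydroxyls being equivalent so that either outcome is the same compound; the two stereocenters of the tartrate pool are carried through and become C13 and C14.

**Step 11**
Reactants: 16 [(4S,5S)-5-{[(tert-butyldimethylsilyl)oxy]methyl}-2,2-dimethyl-1,3-dioxolan-4-yl]methanol
Product: 17 [(4S,5S)-5-{[(tert-butyldimethylsilyl)oxy]methyl}-2,2-dimethyl-1,3-dioxolan-4-yl]methyl trifluoromethanesulfonate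
Conditions: Tf2O, pyridine, CH2Cl2, −20 °C; cold aqueous work-up, used at once
Reagents that add atoms: trifluoromethanesulfonic anhydride (O=S(=O)(OS(=O)(=O)C(F)(F)F)C(F)(F)F)
Why: Sulfonylation of the primary alcohol at low temperature gives the reactive primary triflate, which is not stored but used directly.

**Step 12**
Reactants: 17 [(4S,5S)-5-{[(tert-butyldimethylsilyl)oxy]methyl}-2,2-dimethyl-1,3-dioxolan-4-yl]methyl trifluoromethanesulfonate; 18 hept-1-yne
Product: 19 tert-butyl(dimethyl){[(4S,5S)-2,2-dimethyl-5-(oct-2-yn-1-yl)-1,3-dioxolan-4-yl]methoxy}silane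
Conditions: 18, n-BuLi, THF, −78 °C; DMPU; then 17, −78 → −10 °C
Reagents that add atoms: none
Why: Triflate alkynylation: SN2 attack of the lithium acetylide at the primary carbon in THF/DMPU should form the C15–C16 bond faster than elimination, and the adjacent stereocenter C14 is not involved.

**Step 13**
Reactants: 19 tert-butyl(dimethyl){[(4S,5S)-2,2-dimethyl-5-(oct-2-yn-1-yl)-1,3-dioxolan-4-yl]methoxy}silane
Product: 20 tert-butyl(dimethyl){[(4S,5S)-2,2-dimethyl-5-[(2Z)-oct-2-en-1-yl]-1,3-dioxolan-4-yl]methoxy}silane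
Conditions: H2 (1 atm), Pd/CaCO3 poisoned with Pb(OAc)2 (Lindlar catalyst), quinoline, hexane/EtOAc, rt
Reagents that add atoms: none
Why: Lindlar semihydrogenation: syn addition of one equivalent of H2 on the poisoned catalyst should stop at the alkene and sets the 16Z geometry.

**Step 14**
Reactants: 20 tert-butyl(dimethyl){[(4S,5S)-2,2-dimethyl-5-[(2Z)-oct-2-en-1-yl]-1,3-dioxolan-4-yl]methoxy}silane
Product: 21 {(4S,5S)-2,2-dimethyl-5-[(2Z)-oct-2-en-1-yl]-1,3-dioxolan-4-yl}methanol
Conditions: Bu4NF, THF, 0 °C → rt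
Reagents that add atoms: none
Why: Fluoride cleavage of the primary silyl ether; the acetonide and the Z-alkene are inert.

**Step 15**
Reactants: 21 {(4S,5S)-2,2-dimethyl-5-[(2Z)-oct-2-en-1-yl]-1,3-dioxolan-4-yl}methanol
Product: 22 (4R,5S)-2,2-dimethyl-5-[(2Z)-oct-2-en-1-yl]-1,3-dioxolane-4-carbaldehyde
Conditions: Dess–Martin periodinane, pyridine, CH2Cl2, 0 °C → rt; used crude
Reagents that add atoms: none
Why: Dess–Martin oxidation under buffered, non-basic conditions should give the α-alkoxy aldehyde without epimerising C13 (the trans-dioxolane is also the thermodynamically preferred isomer) or isomerising the Z-alkene.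

**Step 16**
Reactants: 14 (8R)-8-[(1R,2R)-2-{[(1-phenyl-1H-tetrazol-5-yl)sulfonyl]methyl}cyclopropyl]oxocan-2-one; 22 (4R,5S)-2,2-dimethyl-5-[(2Z)-oct-2-en-1-yl]-1,3-dioxolane-4-carbaldehyde
Product: 23 (8R)-8-[(1R,2S)-2-{(E)-2-[(4S,5S)-2,2-dimethyl-5-[(2Z)-oct-2-en-1-yl]-1,3-dioxolan-4-yl]ethenyl}cyclopropyl]oxocan-2-one
Conditions: 14, KN(SiMe3)2 (1.05 equiv), DME, −55 °C, 20 min; then 22 (1.3 equiv), −55 °C → rt; aq. NH4Cl
Reagents that add atoms: none
Why: Julia–Kocienski olefination: the potassium sulfonyl carbanion adds to the α-alkoxy aldehyde, and Smiles rearrangement with loss of SO2 and the tetrazolate should give the E-alkene (open transition state with K+ in DME), the sulfone CH2 being far more acidic than the lactone α-CH2 so that the lactone is not enolised and C13 is not epimerised at low temperature.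

**Step 17**
Reactants: 23 (8R)-8-[(1R,2S)-2-{(E)-2-[(4S,5S)-2,2-dimethyl-5-[(2Z)-oct-2-en-1-yl]-1,3-dioxolan-4-yl]ethenyl}cyclopropyl]oxocan-2-one
Product: 24 (8R)-8-{(1R,2S)-2-[(1E,3S,4S,6Z)-3,4-dihydroxydodeca-1,6-dien-1-yl]cyclopropyl}oxocan-2-one (CNP0157264.1)
Conditions: AcOH/H2O/THF (3:1:1), 40 °C
Reagents that add atoms: none
Why: Acid-catalysed hydrolysis of the isopropylidene ketal in weakly acidic aqueous medium without an alcohol co-solvent should free the diol without ionising the allylic C13–O bond or opening the lactone, and no stereocenter is touched.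

**Compound list**
1 | pent-4-enoyl chloride | C=CCCC(=O)Cl | starting material
2 | tert-butyldimethyl(prop-2-yn-1-yloxy)silane | C#CCO[Si](C)(C)C(C)(C)C | starting material
3 | 1-[(tert-butyldimethylsilyl)oxy]non-8-en-2-yn-4-one | CC(C)(C)[Si](C)(C)OCC#CC(=O)CCC=C | intermediate
4 | (4R)-1-[(tert-butyldimethylsilyl)oxy]non-8-en-2-yn-4-ol | CC(C)(C)[Si](C)(C)OCC#C[C@H](O)CCC=C | intermediate
5 | (2E,4R)-1-[(tert-butyldimethylsilyl)oxy]nona-2,8-dien-4-ol | CC(C)(C)[Si](C)(C)OC/C=C/[C@H](O)CCC=C | intermediate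
6 | (1R)-1-[(1R,2R)-2-{[(tert-butyldimethylsilyl)oxy]methyl}cyclopropyl]pent-4-en-1-ol | CC(C)(C)[Si](C)(C)OC[C@@H]1C[C@H]1[C@H](O)CCC=C | intermediate
7 | bromoacetyl bromide | BrCC(Br)=O | starting material
8 | (1R)-1-[(1R,2R)-2-{[(tert-butyldimethylsilyl)oxy]methyl}cyclopropyl]pent-4-en-1-yl bromoacetate | CC(C)(C)[Si](C)(C)OC[C@@H]1C[C@H]1[C@H](OC(=O)CBr)CCC=C | intermediate
9 | ester-stabilised C2 radical (2-oxo-2-alkoxyethyl radical of 8) | CC(C)(C)[Si](C)(C)OC[C@@H]1C[C@H]1[C@H](OC(=O)[CH2])CCC=C | intermediate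
10 | cyclised C4 radical ((8R)-8-substituted 2-oxooxocan-5-yl radical) | CC(C)(C)[Si](C)(C)OC[C@@H]1C[C@H]1[C@H]1CC[CH]CCC(=O)O1 | intermediate
11 | (8R)-8-[(1R,2R)-2-{[(tert-butyldimethylsilyl)oxy]methyl}cyclopropyl]oxocan-2-one | CC(C)(C)[Si](C)(C)OC[C@@H]1C[C@H]1[C@H]1CCCCCC(=O)O1 | intermediate
12 | (8R)-8-[(1R,2R)-2-(hydroxymethyl)cyclopropyl]oxocan-2-one | OC[C@@H]1C[C@H]1[C@H]1CCCCCC(=O)O1 | intermediate
13 | (8R)-8-[(1R,2R)-2-{[(1-phenyl-1H-tetrazol-5-yl)sulfanyl]methyl}cyclopropyl]oxocan-2-one | c1ccccc1-n1nnnc1SC[C@@H]1C[C@H]1[C@H]1CCCCCC(=O)O1 | intermediate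
14 | (8R)-8-[(1R,2R)-2-{[(1-phenyl-1H-tetrazol-5-yl)sulfonyl]methyl}cyclopropyl]oxocan-2-one | O=S(=O)(C[C@@H]1C[C@H]1[C@H]1CCCCCC(=O)O1)c1nnnn1-c1ccccc1 | intermediate
15 | [(4S,5S)-2,2-dimethyl-1,3-dioxolane-4,5-diyl]dimethanol | OC[C@@H]1OC(C)(C)O[C@H]1CO | starting material
16 | [(4S,5S)-5-{[(tert-butyldimethylsilyl)oxy]methyl}-2,2-dimethyl-1,3-dioxolan-4-yl]methanol | OC[C@@H]1OC(C)(C)O[C@H]1CO[Si](C)(C)C(C)(C)C | intermediate
17 | [(4S,5S)-5-{[(tert-butyldimethylsilyl)oxy]methyl}-2,2-dimethyl-1,3-dioxolan-4-yl]methyl trifluoromethanesulfonate | O=S(=O)(OC[C@@H]1OC(C)(C)O[C@H]1CO[Si](C)(C)C(C)(C)C)C(F)(F)F | intermediate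
18 | hept-1-yne | C#CCCCCC | starting material
19 | tert-butyl(dimethyl){[(4S,5S)-2,2-dimethyl-5-(oct-2-yn-1-yl)-1,3-dioxolan-4-yl]methoxy}silane | CCCCCC#CC[C@@H]1OC(C)(C)O[C@H]1CO[Si](C)(C)C(C)(C)C | intermediate
20 | tert-butyl(dimethyl){[(4S,5S)-2,2-dimethyl-5-[(2Z)-oct-2-en-1-yl]-1,3-dioxolan-4-yl]methoxy}silane | CCCCC/C=C\C[C@@H]1OC(C)(C)O[C@H]1CO[Si](C)(C)C(C)(C)C | intermediate
21 | {(4S,5S)-2,2-dimethyl-5-[(2Z)-oct-2-en-1-yl]-1,3-dioxolan-4-yl}methanol | CCCCC/C=C\C[C@@H]1OC(C)(C)O[C@H]1CO | intermediate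
22 | (4R,5S)-2,2-dimethyl-5-[(2Z)-oct-2-en-1-yl]-1,3-dioxolane-4-carbaldehyde | CCCCC/C=C\C[C@@H]1OC(C)(C)O[C@H]1C=O | intermediate
23 | (8R)-8-[(1R,2S)-2-{(E)-2-[(4S,5S)-2,2-dimethyl-5-[(2Z)-oct-2-en-1-yl]-1,3-dioxolan-4-yl]ethenyl}cyclopropyl]oxocan-2-one | CCCCC/C=C\C[C@@H]1OC(C)(C)O[C@H]1/C=C/[C@@H]1C[C@H]1[C@H]1CCCCCC(=O)O1 | intermediate
24 | (8R)-8-{(1R,2S)-2-[(1E,3S,4S,6Z)-3,4-dihydroxydodeca-1,6-dien-1-yl]cyclopropyl}oxocan-2-one | CCCCC/C=C\C[C@H](O)[C@@H](O)/C=C/[C@@H]1C[C@H]1[C@H]1CCCCCC(=O)O1 | target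

**Step count**
Total: 17 steps (9 steps to sulfone 14, 6 steps to aldehyde 22, 2 common steps). Longest linear sequence: 11 steps (steps 1–9, 16, 17).

**Steps most likely to fail**

Step 6 (key step). The C2 radical may be reduced by the stannane before it cyclises, or add intermolecularly, so that the eight-membered ring does not close. The fallback closes the ring by metathesis at C3=C4 instead. It sets out from alcohol 6, which is esterified with but-3-enoic acid (DIC, cat. DMAP, CH2Cl2, 0 °C) to (1R)-1-[(1R,2R)-2-{[(tert-butyldimethylsilyl)oxy]methyl}cyclopropyl]pent-4-en-1-yl but-3-enoate F1. Ring-closing metathesis with the second-generation Grubbs catalyst in dilute refluxing CH2Cl2 should give the (4Z)-3,6,7,8-tetrahydro-2H-oxocin-2-one F2. Diimide reduction (2-nitrobenzenesulfonohydrazide, Et3N, CH2Cl2) should saturate the ring alkene without touching the cyclopropane, and the route is rejoined at lactone 11.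

Step 4. The methylene may be delivered with poor facial selectivity, because one carbinol stereocenter has to control an E-alkene. The fallback replaces substrate control by reagent control. It sets out from alcohol 5, which is converted into its 4-methoxybenzyl ether F3 (NaH, PMBCl, Bu4NI, DMF). The primary silyl ether is removed (Bu4NF, THF) to give the primary allylic alcohol F4. A dioxaborolane-mediated asymmetric Simmons–Smith cyclopropanation (Zn(CH2I)2·DME, (4S,5S)-2-butyl-N,N,N′,N′-tetramethyl-1,3,2-dioxaborolane-4,5-dicarboxamide, CH2Cl2, 0 °C) follows. This ligand enantiomer is expected, by analogy with simple E-allylic alcohols, to select the alkene face independently of C7, and should give the cyclopropylmethanol F5. Silylation (TBSCl, imidazole, DMF) to the silyl ether F6 and oxidative removal of the PMB group (DDQ, CH2Cl2/pH 7 buffer) return to alcohol 6.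

Step 17. Acid may ionise the C13–O bond, which is allylic and conjugated with the cyclopropane, leading to allylic transposition or ring opening; acidolysis of the strained lactone may also compete with ketal hydrolysis. The fallback makes the last step non-acidic by changing the diol protection before the coupling. It sets out from silyl ether 20, which is hydrolysed (1 M HCl, THF, rt) to (2S,3S,5Z)-undec-5-ene-1,2,3-triol F7. Persilylation (TESCl, imidazole, DMF) gives the tris-TES ether F8. Swern oxidation, which converts a primary TES ether directly into the aldehyde in the presence of secondary ones, gives (2R,3S,5Z)-2,3-bis[(triethylsilyl)oxy]undec-5-enal F9. Julia–Kocienski coupling with sulfone 14 under the conditions of step 16 should give the bis-TES diene F10, and HF·pyridine in THF/pyridine then releases target 24.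

**Further compounds**
F1 | step 6 | (1R)-1-[(1R,2R)-2-{[(tert-butyldimethylsilyl)oxy]methyl}cyclopropyl]pent-4-en-1-yl but-3-enoate | CC(C)(C)[Si](C)(C)OC[C@@H]1C[C@H]1[C@H](OC(=O)CC=C)CCC=C
F2 | step 6 | (4Z,8R)-8-[(1R,2R)-2-{[(tert-butyldimethylsilyl)oxy]methyl}cyclopropyl]-3,6,7,8-tetrahydro-2H-oxocin-2-one | CC(C)(C)[Si](C)(C)OC[C@@H]1C[C@H]1[C@H]1CC/C=C\CC(=O)O1
F3 | step 4 | tert-butyl{[(2E,4R)-4-[(4-methoxybenzyl)oxy]nona-2,8-dien-1-yl]oxy}dimethylsilane | CC(C)(C)[Si](C)(C)OC/C=C/[C@H](OCc1ccc(OC)cc1)CCC=C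
F4 | step 4 | (2E,4R)-4-[(4-methoxybenzyl)oxy]nona-2,8-dien-1-ol | OC/C=C/[C@H](OCc1ccc(OC)cc1)CCC=C
F5 | step 4 | {(1R,2R)-2-[(1R)-1-[(4-methoxybenzyl)oxy]pent-4-en-1-yl]cyclopropyl}methanol | OC[C@@H]1C[C@H]1[C@H](OCc1ccc(OC)cc1)CCC=C
F6 | step 4 | tert-butyl({(1R,2R)-2-[(1R)-1-[(4-methoxybenzyl)oxy]pent-4-en-1-yl]cyclopropyl}methoxy)dimethylsilane | CC(C)(C)[Si](C)(C)OC[C@@H]1C[C@H]1[C@H](OCc1ccc(OC)cc1)CCC=C
F7 | step 17 | (2S,3S,5Z)-undec-5-ene-1,2,3-triol | CCCCC/C=C\C[C@H](O)[C@@H](O)CO
F8 | step 17 | (2S,3S,5Z)-1,2,3-tris[(triethylsilyl)oxy]undec-5-ene | CCCCC/C=C\C[C@H](O[Si](CC)(CC)CC)[C@@H](O[Si](CC)(CC)CC)CO[Si](CC)(CC)CC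
F9 | step 17 | (2R,3S,5Z)-2,3-bis[(triethylsilyl)oxy]undec-5-enal | CCCCC/C=C\C[C@H](O[Si](CC)(CC)CC)[C@@H](O[Si](CC)(CC)CC)C=O
F10 | step 17 | (8R)-8-{(1R,2S)-2-[(1E,3S,4S,6Z)-3,4-bis[(triethylsilyl)oxy]dodeca-1,6-dien-1-yl]cyclopropyl}oxocan-2-one | CCCCC/C=C\C[C@H](O[Si](CC)(CC)CC)[C@@H](O[Si](CC)(CC)CC)/C=C/[C@@H]1C[C@H]1[C@H]1CCCCCC(=O)O1
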